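The readings are simulated for an exercise, and the scatter is random.

There were 4 questions about this flask, and I took them through one fork.

| flask | substrate | reagent | remark | time |
|---|---|---|---|---|
| Sunday's | 2.5 × 10⁻⁴ M | 0.55 mM | run made earlier |  |
| Friday's | 0.0010 M | 0.55 mM | run made earlier |  |
| Saturday's | 5.0 × 10⁻⁴ M | 0.28 mM | run made earlier |  |
| flask | 5.0 × 10⁻⁴ M | 0.550 mM |  | 10 min |

| run | time / min | product / % |
|---|---|---|
| Sunday's | 0.500 | 19 |
| Sunday's | 1.33 | 33 |
| Sunday's | 3.00 | 33 |
| Sunday's | 8.00 | 33 |
| Friday's | 0.500 | 12 |
| Friday's | 1.33 | 15 |
| Friday's | 3.00 | 13 |
| Friday's | 8.00 | 8 |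
| Saturday's | 0.500 | 6 |
| Saturday's | 1.33 | 13 |
| Saturday's | 3.00 | 13 |
| Saturday's | 8.00 | 12 |

(scatter of a reading: 1.5 percentage points)

- the moment within 10 min at which there is most product
- the amount of product, in percent of the substrate charged, at that time
- earliest time at which at least nineteen twentieths of that best amount are there, in min
- latest time at which they still are, in min

- a species is counted by the substrate in it: one homo dimer A or homo dimer B counts as two
- steps thought possible: 2 substrate -> homo dimer B; 2 substrate -> homo dimer A; intermediate <-> product + by-product; substrate + reagent <-> intermediate

A substrate molecule met either reagent, on the way to product, or another substrate, and was lost to a homo dimer. With [reagent] taken as constant (pseudo-first-order), the odds against product go as [substrate]/[reagent]. I called x the odds at the charge, a selectivity factor as the readings give it, with any return from the intermediate lumped in.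

At odds of zero the fork gives a product share of 100 percent, but that is a limit of the formula and not of the flask, whose steps towards product can run back. With the odds frozen at x, it is one over one plus x. But [substrate] falls, the odds improve, and averaging over that fall gives the logarithm of one plus x, divided by x, which lies between them.

Sunday's plateau of 33% makes x 5.83. Scaled by [substrate]/[reagent], this gives 23.3 for Friday and a share of 13.7%, against a reading of 15%. For Saturday it gives 22.9 and 13.9%, against 13%.

For the flask, x is 11.7, so the frozen share is 7.90% and the averaged share 21.8%, higher. That much product takes about 19.8% of the reagent charged. Friday's product fell after its peak and Sunday's held, so I expected a slow fall in the flask after a peak between 1.33 min and 3.00 min.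

The forecast, “Interpolating on a log scale”, gave 23% at 2 min, held from 1 min to 5.5 min. The flask gave 21.9% at 1.87 min, held from 1.05 min to 4.02 min.

    2 substrate → homo dimer B (k = 0.111 /M/s)
    2 substrate → homo dimer A (k = 171 /M/s)
    intermediate ⇌ product + by-product (K = 7.73 × 10⁻⁴ M, k = 0.0599 /s)
    substrate + reagent ⇌ intermediate (K = 1820 /M, k = 80.4 /M/s)

The neighbour flask, charged with 1.3 × 10⁻⁴ M of substrate and the same reagent, has x of 3.03, smaller than the flask's, and the averaged share is then 46.0%. Its best was 49.1%. At 10.0 min homo dimer A held 45.4% of its substrate and product 47.0%.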